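One question stands, and one quantity answers it.

| flask | electrophile | nucleophile | remark | time |
|---|---|---|---|---|
| Monday's | 0.019 M | 0.0057 M | run made earlier |  |
| flask | 0.019 M |  |  | 4.0 d |

Monday's run (percent of the electrophile charged)

| time / h | product / % | electrophile / % |
|---|---|---|
| 1.50 | 0.9 | 99.2 |
| 4.00 | 2.2 | 97.3 |
| 8.00 | 3.0 | 94.8 |
| 20.0 | 7.5 | 88.3 |

(scatter of a reading: 0.3 percentage points)

- the concentration of nucleophile at which the part of the electrophile that has reacted at 4.0 d is just 50%, in M

- the amount of nucleophile is what is sought; it is there from the start
- what has gone from electrophile into another species counts as reacted, even if it can come back

Work in fractions of the electrophile charge, and take two assumptions of your own: each electrophile gone costs one nucleophile, and the loss per hour of the surviving electrophile follows free nucleophile. Count the gap between electrophile gone and product as gone.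

Monday's run starts with nucleophile at 0.300, and by 20.0 h its electrophile reading is down by 11.7%, which the first assumption takes from nucleophile as well, so the logarithmic mean of nucleophile over that time is 0.237. That reading gives the halving dose, 26.4 h: the time that would take away half of the electrophile with nucleophile held at 0.019 M.

Now run the new flask slowly. Over 4.0 d, nucleophile must average 0.275. In the first instants it stands at its charge, and 50% of the electrophile charge must be spent by the end. A straight-line mean asks for a start of 0.525, which leaves a tail of 0.0250. Put that back and go round once more with the logarithmic mean: the start becomes 0.597, or 0.0113 M, and the end 0.0970. Nucleophile is the limiting reagent, charged at less than the electrophile. In this reckoning it falls from 0.597 to 0.0970, so watch the loss per hour of the surviving electrophile run faster at the start than at the end.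

The forecast stands at 0.011 M, with the rider “Reversibility would push this higher”. The flask gives 0.0113 M, against my 0.0113 M.

    electrophile + nucleophile → acid set free + product (k = 2.40 × 10⁻⁴ M⁻¹ s⁻¹)
    nucleophile + acid set free ⇌ protonated nucleophile, settled at all times (K = 10000 M⁻¹)
    electrophile + acid set free ⇌ idle adduct, settled at all times (K = 3700 M⁻¹)

At 1.02 d in this flask, the product step gives nucleophile a half-life of 2.3 d, shorter than the electrophile's 5.0 d. At 4.00 d the electrophile's half-life by that step has reached 13 d, longer than the run. Spread over 4.0 d in this flask, the halving dose asks for a mean free nucleophile of 46.0% of its charge, and 40.1% of that charge stands free at 2.00 d. In the run with twice the electrophile and the rest unchanged, 43.3% of its electrophile has reacted at the end, which counts as 81.9% of one halving dose received.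

Readings and results come from a simulation with constants of no real substance.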